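Ring A of the apigenin half is not coupled to ring B; it is built around the biaryl carbon. The carbon of ring A that holds ring B (flavone C6) has an oxygen-bearing neighbour on each side (C5, C7); this three-carbon unit is a 2-arylmalonate, used as its bis(2,4,6-trichlorophenyl) ester with ring B present as a bromo-bis(benzyloxy)phenyl group. The remaining carbons C8, C8a and C4a are the methyl group, C6 and C5 of a 6-methyl-2-arylpyran-4-one whose ring oxygen is already O1. One operation joins them: acylation of the pyranone dienolate at CH3, then closure of a dienylketene onto C5. The bromide later receives the (2S)-flavanone.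

Key step: step 10

Remark: the (R)-ligand in step 15 is chosen on the assumption that the chromone presents the same face to the aryl–palladium bond as 3-substituted cyclic enones do; if the sense proves opposite, the ligand antipode is used.

Step 1
Reactants: 1 5-bromo-2-hydroxy-3-methoxybenzaldehyde
Product: 2 5-bromo-2,3-dihydroxybenzaldehyde
Conditions: BBr3, CH2Cl2, −78 °C to rt; H2O
Reagents that add atoms: none
Why: BBr3 cleavage of the aryl methyl ether (Lewis-acid demethylation) is routine for guaiacol-type aldehydes, and neither the aldehyde nor the aryl bromide reacts at these temperatures.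

Step 2
Reactants: 2 5-bromo-2,3-dihydroxybenzaldehyde
Product: 3 2,3-bis(benzyloxy)-5-bromobenzaldehyde
Conditions: BnBr, K2CO3, DMF, 60 °C
Reagents that add atoms: benzyl bromide, BrCc1ccccc1
Why: Williamson ether synthesis on both phenoxides, the benzyl groups being chosen because they should survive every later acid, base and palladium step and all leave together in the last hydrogenolysis.

Step 3
Reactants: 3 2,3-bis(benzyloxy)-5-bromobenzaldehyde
Product: 4 1,2-bis(benzyloxy)-5-bromo-3-[2-(methylsulfanyl)-2-(methylsulfinyl)ethenyl]benzene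
Conditions: CH3S(O)CH2SCH3, BnMe3N+ OH− (Triton B, cat.), THF, reflux
Reagents that add atoms: methyl (methylsulfinyl)methyl sulfide, CSCS(C)=O
Why: Knoevenagel condensation of the non-enolisable aldehyde with the acidic methylene of formaldehyde dimethyl dithioacetal S-oxide gives the ketene dithioacetal S-oxide, a masked arylacetic acid, without touching the aryl bromide.

Step 4
Reactants: 4 1,2-bis(benzyloxy)-5-bromo-3-[2-(methylsulfanyl)-2-(methylsulfinyl)ethenyl]benzene
Product: 5 ethyl 2-[2,3-bis(benzyloxy)-5-bromophenyl]acetate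
Conditions: HCl (dry), EtOH, 0 °C to rt
Reagents that add atoms: ethanol, CCO
Why: acid-promoted ethanolysis of the ketene dithioacetal S-oxide (protonation at the benzylic carbon, addition of ethanol to the thionium ion, Pummerer-type loss of both sulfur groups) gives the arylacetic ester in which the former aldehyde carbon is the benzylic CH2.

Step 5
Reactants: 5 ethyl 2-[2,3-bis(benzyloxy)-5-bromophenyl]acetate
Product: 6 diethyl 2-[2,3-bis(benzyloxy)-5-bromophenyl]malonate
Conditions: NaH, (EtO)2CO (excess), THF, reflux; aq. HCl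
Reagents that add atoms: diethyl carbonate, CCOC(=O)OCC
Why: crossed Claisen condensation of the ester enolate with excess diethyl carbonate is driven by deprotonation of the arylmalonate formed, and the excess carbonate suppresses self-condensation.

Step 6
Reactants: 6 diethyl 2-[2,3-bis(benzyloxy)-5-bromophenyl]malonate
Product: 7 2-[2,3-bis(benzyloxy)-5-bromophenyl]malonic acid
Conditions: LiOH·H2O, THF/H2O, rt; 1 M HCl, 0 °C
Reagents that add atoms: lithium hydroxide, [Li+].[OH-]
Why: saponification of both esters at room temperature followed by cold acidification gives the arylmalonic acid, which decarboxylates only on heating and is therefore used without delay.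

Step 7
Reactants: 7 2-[2,3-bis(benzyloxy)-5-bromophenyl]malonic acid; 8 2,4,6-trichlorophenol (two equivalents enter the product)
Product: 9 bis(2,4,6-trichlorophenyl) 2-[2,3-bis(benzyloxy)-5-bromophenyl]malonate
Conditions: 8 (2.2 equiv), DCC (2.2 equiv), CH2Cl2, 0 °C to rt
Reagents that add atoms: 2,4,6-trichlorophenol (the second equivalent of 8), Oc1c(Cl)cc(Cl)cc1Cl
Why: twofold carbodiimide esterification at or below room temperature activates each carboxyl group in turn (through the O-acylisourea or the derived ketene) toward one molecule of the acidic phenol, so that two molecules of 8 are taken up, and it avoids hot acidic conditions under which the ortho benzyloxy group could lactonise onto the acyl carbon.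

Step 8
Reactants: 10 acetylacetone; 11 methyl 4-(benzyloxy)benzoate
Product: 12 1-[4-(benzyloxy)phenyl]hexane-1,3,5-trione
Conditions: NaH (excess), DME, reflux; aq. HCl
Reagents that add atoms: none
Why: Claisen acylation of the acetylacetone dianion takes place at the terminal methyl carbon, its more basic and more nucleophilic site, and excess hydride drives the reaction by deprotonating the triketone formed.

Step 9
Reactants: 12 1-[4-(benzyloxy)phenyl]hexane-1,3,5-trione
Product: 13 2-[4-(benzyloxy)phenyl]-6-methyl-4H-pyran-4-one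
Conditions: TsOH·H2O (cat.), toluene, reflux, Dean–Stark
Reagents that add atoms: none
Why: acid-catalysed cyclodehydration of the 1,3,5-triketone (enol oxygen onto the distal carbonyl, then loss of water) gives the 4-pyranone under conditions that leave the benzyl ether intact.

Step 10
Reactants: 9 bis(2,4,6-trichlorophenyl) 2-[2,3-bis(benzyloxy)-5-bromophenyl]malonate; 13 2-[4-(benzyloxy)phenyl]-6-methyl-4H-pyran-4-one
Product: 18 6-[2,3-bis(benzyloxy)-5-bromophenyl]-2-[4-(benzyloxy)phenyl]-5,7-dihydroxy-4H-chromen-4-one, via lithium dienolate 14 (not isolated), via arylketene ester 15 (not isolated), via keto ester 16 (not isolated), via dienylketene 17 (not isolated)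
Conditions: 13 (2.1 equiv), LiN(SiMe3)2 (2.0 equiv), THF, −78 °C; 9 (1 equiv), −78 to 0 °C; AcOH; solvent switch to toluene, 110 °C
Reagents that add atoms: none
Why: Proposed new method: one equivalent of dienolate 14 acts as base toward the acidic malonate C–H of 9, the lithium malonate expels 2,4,6-trichlorophenoxide (E1cB) to give ketene 15, and the second equivalent of 14 adds through its exocyclic carbon (vinylogous Claisen acylation) so that 16 is born as a stabilised enolate that resists a second acylation. After neutralisation and heating, the enol of 16 loses the second trichlorophenol to give an acylketene whose enol 17 is a dienylketene built from the ketene C=C, the enol C=C and the pyranone C5=C6 bond. Ring A then closes by thermal disrotatory 6π-electrocyclisation that bonds the ketene carbon to pyranone C5 (six-membered carbocycle, no new stereocentre), and tautomerisation of the cyclohexadienone gives the 5,7-dihydroxy arene. The closest known reaction types are the thermal condensation of bis(2,4,6-trichlorophenyl) malonates with 1,3-dinucleophiles, the acylation of lithiated 2-methylpyran-4-ones at the methyl carbon, and the 6π ring closure of dienylketenes formed by opening of vinylcyclobutenones. The step needs acylation at carbon and closure at C5 only, which the substrate secures because the methyl group is the sole acidic carbon of 13, C5 is the only nucleophilic atom that the ketene can reach through a six-membered transition state, and capture of either ketene by oxygen nucleophiles (trichlorophenol, the dienolate oxygen) gives activated esters that can re-enter the pathway. Since the two acyl groups of the malonate are equivalent, either order of the two C–C bond formations leads to the same 6-aryl flavone and an 8-aryl isomer has no pathway.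

Step 11
Reactants: 18 6-[2,3-bis(benzyloxy)-5-bromophenyl]-2-[4-(benzyloxy)phenyl]-5,7-dihydroxy-4H-chromen-4-one
Product: 19 5,7-bis(benzyloxy)-6-[2,3-bis(benzyloxy)-5-bromophenyl]-2-[4-(benzyloxy)phenyl]-4H-chromen-4-one
Conditions: BnBr, Cs2CO3, DMF, 70 °C
Reagents that add atoms: benzyl bromide, BrCc1ccccc1
Why: Williamson benzylation of both phenols, with caesium carbonate and warming to overcome the hydrogen bond of the 5-hydroxyl to the carbonyl group and the flanking aryl ring, removes acidic protons before the two palladium steps.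

Step 12
Reactants: 19 5,7-bis(benzyloxy)-6-[2,3-bis(benzyloxy)-5-bromophenyl]-2-[4-(benzyloxy)phenyl]-4H-chromen-4-one
Product: 21 (3,4-bis(benzyloxy)-5-{5,7-bis(benzyloxy)-2-[4-(benzyloxy)phenyl]-4-oxo-4H-chromen-6-yl}phenyl)boronic acid, via pinacol boronate 20 (not isolated)
Conditions: B2pin2, PdCl2(dppf), KOAc, 1,4-dioxane, 90 °C; filtration, then NaIO4, NH4OAc, acetone/H2O, rt
Reagents that add atoms: bis(pinacolato)diboron, CC1(C)OB(B2OC(C)(C)C(C)(C)O2)OC1(C)C; water, O
Why: Miyaura borylation of the unhindered aryl bromide (oxidative addition to zerovalent palladium, acetate-assisted transmetalation with the diboron, reductive elimination) followed by periodate cleavage of the pinacol released on hydrolysis gives the free boronic acid needed for transmetalation to cationic palladium in step 15.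

Step 13
Reactants: 22 1-(2,4,6-trihydroxyphenyl)ethan-1-one
Product: 23 1-[2,4-bis(benzyloxy)-6-hydroxyphenyl]ethan-1-one
Conditions: BnBr (2 equiv), K2CO3, DMF, rt
Reagents that add atoms: benzyl bromide, BrCc1ccccc1
Why: selective Williamson benzylation in which the 4-hydroxyl and one ortho hydroxyl react while the last ortho hydroxyl, hydrogen-bonded to the acetyl group, stays free.

Step 14
Reactants: 23 1-[2,4-bis(benzyloxy)-6-hydroxyphenyl]ethan-1-one
Product: 25 5,7-bis(benzyloxy)-4H-chromen-4-one, via enaminone 24 (not isolated)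
Conditions: Me2NCH(OMe)2, toluene, 100 °C; then conc. HCl, CH2Cl2, 40 °C
Reagents that add atoms: N,N-dimethylformamide dimethyl acetal, COC(OC)N(C)C
Why: condensation of the methyl ketone with the formamide acetal gives the enaminone, and acid then triggers conjugate addition of the phenol and loss of dimethylamine (6-endo addition–elimination) to close the chromone ring.

Step 15
Reactants: 21 (3,4-bis(benzyloxy)-5-{5,7-bis(benzyloxy)-2-[4-(benzyloxy)phenyl]-4-oxo-4H-chromen-6-yl}phenyl)boronic acid; 25 5,7-bis(benzyloxy)-4H-chromen-4-one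
Product: 26 (2S)-5,7-bis(benzyloxy)-2-(3,4-bis(benzyloxy)-5-{5,7-bis(benzyloxy)-2-[4-(benzyloxy)phenyl]-4-oxo-4H-chromen-6-yl}phenyl)-2,3-dihydro-4H-chromen-4-one
Conditions: 25 (1.5 equiv), Pd(OCOCF3)2 (10 mol%), (R)-t-BuPyOX (12 mol%), NH4PF6 (30 mol%), H2O (5 equiv), ClCH2CH2Cl, 60 °C
Reagents that add atoms: none
Why: palladium-catalysed asymmetric conjugate addition of an arylboronic acid to a chromone, in which transmetalation to the cationic divalent palladium–pyridine-oxazoline complex is followed by enantio-determining insertion of C2=C3 of 25 into the Pd–aryl bond on the face left open by the tert-butyl group of the ligand (aryl to the Re face of C2, giving 2S) and by protonation of the palladium enolate by water, the 2-aryl-substituted flavone unit of 21 being too hindered to act as acceptor.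

Step 16
Reactants: 26 (2S)-5,7-bis(benzyloxy)-2-(3,4-bis(benzyloxy)-5-{5,7-bis(benzyloxy)-2-[4-(benzyloxy)phenyl]-4-oxo-4H-chromen-6-yl}phenyl)-2,3-dihydro-4H-chromen-4-one
Product: 27 (2S)-2-{3,4-dihydroxy-5-[5,7-dihydroxy-2-(4-hydroxyphenyl)-4-oxo-4H-chromen-6-yl]phenyl}-5,7-dihydroxy-2,3-dihydro-4H-chromen-4-one (CNP0176432.1)
Conditions: H2 (1 atm), 10% Pd/C, THF/MeOH, rt
Reagents that add atoms: none
Why: hydrogenolysis of the seven benzyl ethers over palladium under neutral conditions at room temperature should leave the flavone C2=C3 bond, both carbonyl groups and the configuration at C2 of the flavanone untouched, because the stereocentre is never exposed to base.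

Compound list
1 | 5-bromo-2-hydroxy-3-methoxybenzaldehyde | COc1cc(Br)cc(C=O)c1O | starting material
2 | 5-bromo-2,3-dihydroxybenzaldehyde | O=Cc1cc(Br)cc(O)c1O | intermediate
3 | 2,3-bis(benzyloxy)-5-bromobenzaldehyde | O=Cc1cc(Br)cc(OCc2ccccc2)c1OCc1ccccc1 | intermediate
4 | 1,2-bis(benzyloxy)-5-bromo-3-[2-(methylsulfanyl)-2-(methylsulfinyl)ethenyl]benzene (E/Z mixture, racemic at sulfur) | CSC(=Cc1cc(Br)cc(OCc2ccccc2)c1OCc1ccccc1)S(C)=O | intermediate
5 | ethyl 2-[2,3-bis(benzyloxy)-5-bromophenyl]acetate | CCOC(=O)Cc1cc(Br)cc(OCc2ccccc2)c1OCc1ccccc1 | intermediate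
6 | diethyl 2-[2,3-bis(benzyloxy)-5-bromophenyl]malonate | CCOC(=O)C(C(=O)OCC)c1cc(Br)cc(OCc2ccccc2)c1OCc1ccccc1 | intermediate
7 | 2-[2,3-bis(benzyloxy)-5-bromophenyl]malonic acid | OC(=O)C(C(=O)O)c1cc(Br)cc(OCc2ccccc2)c1OCc1ccccc1 | intermediate
8 | 2,4,6-trichlorophenol | Oc1c(Cl)cc(Cl)cc1Cl | starting material
9 | bis(2,4,6-trichlorophenyl) 2-[2,3-bis(benzyloxy)-5-bromophenyl]malonate | O=C(Oc1c(Cl)cc(Cl)cc1Cl)C(C(=O)Oc1c(Cl)cc(Cl)cc1Cl)c1cc(Br)cc(OCc2ccccc2)c1OCc1ccccc1 | intermediate
10 | acetylacetone (pentane-2,4-dione) | CC(=O)CC(C)=O | starting material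
11 | methyl 4-(benzyloxy)benzoate | COC(=O)c1ccc(OCc2ccccc2)cc1 | starting material
12 | 1-[4-(benzyloxy)phenyl]hexane-1,3,5-trione | CC(=O)CC(=O)CC(=O)c1ccc(OCc2ccccc2)cc1 | intermediate
13 | 2-[4-(benzyloxy)phenyl]-6-methyl-4H-pyran-4-one | Cc1cc(=O)cc(-c2ccc(OCc3ccccc3)cc2)o1 | intermediate
14 | lithium 6-[4-(benzyloxy)phenyl]-2-methylidene-2H-pyran-4-olate (dienolate of 13, formed in the flask) | [Li+].[O-]C1=CC(=C)OC(c2ccc(OCc3ccccc3)cc2)=C1 | intermediate
15 | 2,4,6-trichlorophenyl 2-[2,3-bis(benzyloxy)-5-bromophenyl]-3-oxoprop-2-enoate (ketene, formed in the flask) | O=C=C(C(=O)Oc1c(Cl)cc(Cl)cc1Cl)c1cc(Br)cc(OCc2ccccc2)c1OCc1ccccc1 | intermediate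
16 | 2,4,6-trichlorophenyl 2-[2,3-bis(benzyloxy)-5-bromophenyl]-4-{6-[4-(benzyloxy)phenyl]-4-oxo-4H-pyran-2-yl}-3-oxobutanoate (formed in the flask) | O=C(Oc1c(Cl)cc(Cl)cc1Cl)C(C(=O)Cc1cc(=O)cc(-c2ccc(OCc3ccccc3)cc2)o1)c1cc(Br)cc(OCc2ccccc2)c1OCc1ccccc1 | intermediate
17 | 2-[2,3-bis(benzyloxy)-5-bromophenyl]-4-{6-[4-(benzyloxy)phenyl]-4-oxo-4H-pyran-2-yl}-3-hydroxybuta-1,3-dien-1-one (dienylketene, ketene carbon and pyranone cis on the enol double bond, formed in the flask) | O=C=C(/C(O)=C\c1cc(=O)cc(-c2ccc(OCc3ccccc3)cc2)o1)c1cc(Br)cc(OCc2ccccc2)c1OCc1ccccc1 | intermediate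
18 | 6-[2,3-bis(benzyloxy)-5-bromophenyl]-2-[4-(benzyloxy)phenyl]-5,7-dihydroxy-4H-chromen-4-one | O=c1cc(-c2ccc(OCc3ccccc3)cc2)oc2cc(O)c(-c3cc(Br)cc(OCc4ccccc4)c3OCc3ccccc3)c(O)c12 | intermediate
19 | 5,7-bis(benzyloxy)-6-[2,3-bis(benzyloxy)-5-bromophenyl]-2-[4-(benzyloxy)phenyl]-4H-chromen-4-one | O=c1cc(-c2ccc(OCc3ccccc3)cc2)oc2cc(OCc3ccccc3)c(-c3cc(Br)cc(OCc4ccccc4)c3OCc3ccccc3)c(OCc3ccccc3)c12 | intermediate
20 | 5,7-bis(benzyloxy)-6-[2,3-bis(benzyloxy)-5-(4,4,5,5-tetramethyl-1,3,2-dioxaborolan-2-yl)phenyl]-2-[4-(benzyloxy)phenyl]-4H-chromen-4-one (not isolated) | CC1(C)OB(c2cc(OCc3ccccc3)c(OCc3ccccc3)c(-c3c(OCc4ccccc4)cc4oc(-c5ccc(OCc6ccccc6)cc5)cc(=O)c4c3OCc3ccccc3)c2)OC1(C)C | intermediate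
21 | (3,4-bis(benzyloxy)-5-{5,7-bis(benzyloxy)-2-[4-(benzyloxy)phenyl]-4-oxo-4H-chromen-6-yl}phenyl)boronic acid | OB(O)c1cc(OCc2ccccc2)c(OCc2ccccc2)c(-c2c(OCc3ccccc3)cc3oc(-c4ccc(OCc5ccccc5)cc4)cc(=O)c3c2OCc2ccccc2)c1 | intermediate
22 | 1-(2,4,6-trihydroxyphenyl)ethan-1-one | CC(=O)c1c(O)cc(O)cc1O | starting material
23 | 1-[2,4-bis(benzyloxy)-6-hydroxyphenyl]ethan-1-one | CC(=O)c1c(O)cc(OCc2ccccc2)cc1OCc1ccccc1 | intermediate
24 | (E)-1-[2,4-bis(benzyloxy)-6-hydroxyphenyl]-3-(dimethylamino)prop-2-en-1-one (not isolated) | CN(C)/C=C/C(=O)c1c(O)cc(OCc2ccccc2)cc1OCc1ccccc1 | intermediate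
25 | 5,7-bis(benzyloxy)-4H-chromen-4-one | O=c1ccoc2cc(OCc3ccccc3)cc(OCc3ccccc3)c12 | intermediate
26 | (2S)-5,7-bis(benzyloxy)-2-(3,4-bis(benzyloxy)-5-{5,7-bis(benzyloxy)-2-[4-(benzyloxy)phenyl]-4-oxo-4H-chromen-6-yl}phenyl)-2,3-dihydro-4H-chromen-4-one | O=C1C[C@@H](c2cc(OCc3ccccc3)c(OCc3ccccc3)c(-c3c(OCc4ccccc4)cc4oc(-c5ccc(OCc6ccccc6)cc5)cc(=O)c4c3OCc3ccccc3)c2)Oc2cc(OCc3ccccc3)cc(OCc3ccccc3)c21 | intermediate
27 | (2S)-2-{3,4-dihydroxy-5-[5,7-dihydroxy-2-(4-hydroxyphenyl)-4-oxo-4H-chromen-6-yl]phenyl}-5,7-dihydroxy-2,3-dihydro-4H-chromen-4-one | O=C1C[C@@H](c2cc(O)c(O)c(-c3c(O)cc4oc(-c5ccc(O)cc5)cc(=O)c4c3O)c2)Oc2cc(O)cc(O)c21 | target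

Total step count: 16. Longest linear sequence: 12 steps (steps 1–7, 10, 11, 12, 15, 16).

Steps most likely to fail

Step 10 (proposed new method). Proton transfer from the acidic malonate may consume the dienolate without C–C bond formation if the ketene oligomerises faster than it is trapped. The dienolate may also be acylated on oxygen. In the thermal stage the acylketene may dimerise, or be captured by the ortho benzyloxy oxygen with loss of the benzyl group, instead of cyclising. The fallback gives up the ring construction and makes the biaryl bond by Suzuki–Miyaura coupling, all of it known chemistry. It does not set out from a numbered compound but from commercial 3,5-dibromo-2-hydroxybenzaldehyde and apigenin, and it comes back to the route at 19. Dakin oxidation (H2O2, NaOH) of 3,5-dibromo-2-hydroxybenzaldehyde should give 3,5-dibromobenzene-1,2-diol F1, and benzylation (BnBr, K2CO3, DMF) 1,2-bis(benzyloxy)-3,5-dibromobenzene F2. Bromine–lithium exchange (n-BuLi, Et2O, −78 °C), directed to the bromide ortho to the benzyloxy group, gives [2,3-bis(benzyloxy)-5-bromophenyl]lithium F3, which is quenched with B(OiPr)3 and aqueous HCl to [2,3-bis(benzyloxy)-5-bromophenyl]boronic acid F4. Apigenin is benzylated at O7 and O4' (BnBr, K2CO3, acetone, reflux) to 7-(benzyloxy)-2-[4-(benzyloxy)phenyl]-5-hydroxy-4H-chromen-4-one F5. Iodination next to the free chelated 5-hydroxyl (BnMe3N+ ICl2−, CaCO3, CH2Cl2/MeOH) gives 7-(benzyloxy)-2-[4-(benzyloxy)phenyl]-5-hydroxy-6-iodo-4H-chromen-4-one F6, and benzylation at O5 (BnBr, Cs2CO3, DMF) gives 5,7-bis(benzyloxy)-2-[4-(benzyloxy)phenyl]-6-iodo-4H-chromen-4-one F7. Coupling of F7 with F4 (Pd(PPh3)4, K2CO3, DME/H2O, 85 °C) should give 19, because zerovalent palladium inserts into the C–I bond much faster than into the C–Br bond.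

Step 15. Transmetalation of the bulky, electron-rich boronic acid may be slow enough for protodeboronation to compete, the facial selectivity may be poor with so large an aryl group, and the flavanone may open and close again with loss of configuration. The fallback sets out from bromide 19 and comes back at 26 through a chalcone. Palladium-catalysed formylation of 19 (Pd(OAc)2, di(1-adamantyl)-n-butylphosphine, CO/H2, TMEDA, toluene, 100 °C) gives 3,4-bis(benzyloxy)-5-{5,7-bis(benzyloxy)-2-[4-(benzyloxy)phenyl]-4-oxo-4H-chromen-6-yl}benzaldehyde F8. Claisen–Schmidt condensation with acetophenone 23 (KOH, EtOH/THF, rt) gives (E)-1-[2,4-bis(benzyloxy)-6-hydroxyphenyl]-3-(3,4-bis(benzyloxy)-5-{5,7-bis(benzyloxy)-2-[4-(benzyloxy)phenyl]-4-oxo-4H-chromen-6-yl}phenyl)prop-2-en-1-one F9. Enantioselective intramolecular oxa-Michael addition under a quinidine- or quinine-derived bifunctional thiourea catalyst (the pseudoenantiomer selective for 2S being chosen by trial), with enrichment on a chiral stationary phase where needed, then gives 26.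

Step 16. Reduction may go too far (flavone C2=C3, flavanone C4=O, hydrogenolytic opening of the benzylic C2–O1 bond), or debenzylation may stall as partly deprotected material loses solubility. The fallback sets out from 26 and reaches 27 directly by non-reductive debenzylation with BCl3 and pentamethylbenzene as benzyl-cation scavenger (CH2Cl2, −78 °C); no new compound lies on its way.

Further compounds
F1 | step 10 | 3,5-dibromobenzene-1,2-diol | Oc1cc(Br)cc(Br)c1O
F2 | step 10 | 1,2-bis(benzyloxy)-3,5-dibromobenzene | Brc1cc(Br)c(OCc2ccccc2)c(OCc2ccccc2)c1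
F3 | step 10 | [2,3-bis(benzyloxy)-5-bromophenyl]lithium | [Li]c1cc(Br)cc(OCc2ccccc2)c1OCc1ccccc1
F4 | step 10 | [2,3-bis(benzyloxy)-5-bromophenyl]boronic acid | OB(O)c1cc(Br)cc(OCc2ccccc2)c1OCc1ccccc1
F5 | step 10 | 7-(benzyloxy)-2-[4-(benzyloxy)phenyl]-5-hydroxy-4H-chromen-4-one | O=c1cc(-c2ccc(OCc3ccccc3)cc2)oc2cc(OCc3ccccc3)cc(O)c12
F6 | step 10 | 7-(benzyloxy)-2-[4-(benzyloxy)phenyl]-5-hydroxy-6-iodo-4H-chromen-4-one | O=c1cc(-c2ccc(OCc3ccccc3)cc2)oc2cc(OCc3ccccc3)c(I)c(O)c12
F7 | step 10 | 5,7-bis(benzyloxy)-2-[4-(benzyloxy)phenyl]-6-iodo-4H-chromen-4-one | O=c1cc(-c2ccc(OCc3ccccc3)cc2)oc2cc(OCc3ccccc3)c(I)c(OCc3ccccc3)c12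
F8 | step 15 | 3,4-bis(benzyloxy)-5-{5,7-bis(benzyloxy)-2-[4-(benzyloxy)phenyl]-4-oxo-4H-chromen-6-yl}benzaldehyde | O=Cc1cc(OCc2ccccc2)c(OCc2ccccc2)c(-c2c(OCc3ccccc3)cc3oc(-c4ccc(OCc5ccccc5)cc4)cc(=O)c3c2OCc2ccccc2)c1
F9 | step 15 | (E)-1-[2,4-bis(benzyloxy)-6-hydroxyphenyl]-3-(3,4-bis(benzyloxy)-5-{5,7-bis(benzyloxy)-2-[4-(benzyloxy)phenyl]-4-oxo-4H-chromen-6-yl}phenyl)prop-2-en-1-one | O=C(/C=C/c1cc(OCc2ccccc2)c(OCc2ccccc2)c(-c2c(OCc3ccccc3)cc3oc(-c4ccc(OCc5ccccc5)cc4)cc(=O)c3c2OCc2ccccc2)c1)c1c(O)cc(OCc2ccccc2)cc1OCc1ccccc1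
F0 | step 16 | none | none
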